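**Retrosynthetic overview**
1. The acid-labile spiro-2,3-dihydrofuran (C13–C16) is closed last, under basic conditions, by endo cycloisomerisation of a C13-ethynyl/C16-carbinol pair.
2. The 6-oxo/7β-OH/8α-OAc/8β-Me array comes from a Δ6-8-ketone by 1,2-methylation with in situ acetylation, syn-dihydroxylation and selective oxidation of the C6 alcohol.
3. Key disconnection: ring B, the C9–C10 bond and the C9 spiro-tetrahydrofuran form together. A cis-hydrindan-8-ol carrying the whole C9–C16 chain as an alkynyl group undergoes a pinacol-type ring expansion in which C10 shifts from C8 to a C9 oxocarbenium ion.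
4. The cis-hydrindanone comes from (R)-4-silyloxycyclopentenone, homoprenyl bromide and MeI. The C9–C16 alkynol comes from 2-bromoallyl alcohol, TMS-acetylene and acetylene.
5. Ring order: cyclopentane (bought), then ring A, then tetrahydrofuran plus ring B in one step, then dihydrofuran.

Assumption: the SMILES is read literally with labdane numbering (β = face of the C10 methyl): 5β-H (rings A/B cis), 7β-OH, 8α-OAc/8β-Me, 9α-O, 13S, which is (5R,7R,8R,9S,10S,13S).

**Step 1**
Reactants: 1 (4R)-4-[(tert-butyldimethylsilyl)oxy]cyclopent-2-en-1-one; 2 5-bromo-2-methylpent-2-ene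
Product: 4 (4R)-4-(5-bromo-2-methylpentan-2-yl)cyclopent-2-en-1-one, via trans silyloxy ketone adduct 3 (not isolated)
Conditions: Fe(acac)3 (30 mol %), PhSiH3 (2.5 equiv), 2 (3 equiv), EtOH, 60 °C; then DBU (1.2 equiv), rt
Reagents that add atoms: none
Why: Iron-hydride hydrogen atom transfer to 2 gives the tertiary C4 radical, which adds Giese-fashion to C5 anti to the bulky silyloxy group (this sets C5), and DBU then expels silanolate by E1cB so that the new C6=C7 enone blocks C7 against enolisation in step 2 (MHAT reductive olefin coupling, then β-elimination).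

**Step 2**
Reactants: 4 (4R)-4-(5-bromo-2-methylpentan-2-yl)cyclopent-2-en-1-one
Product: 6 (3aR,7aS)-4,4,7a-trimethyl-3a,4,5,6,7,7a-hexahydro-1H-inden-1-one, via cis-bicyclic enone 5 (not isolated)
Conditions: LiN(SiMe3)2 (1.1 equiv), THF/DMPU, −78 → 0 °C; then LiN(i-Pr)2 (1.2 equiv), −78 °C; MeI (3 equiv), −78 → −20 °C
Reagents that add atoms: iodomethane, CI
Why: Kinetic α'-deprotonation at C10 and 6-exo-tet displacement of the tethered bromide can close ring A only on the face carrying the C5 side chain (cis fusion), and the second cross-conjugated enolate is methylated on the open convex face syn to H-5, which sets quaternary C10 with its methyl cis to H-5 (sequential enolate alkylations).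

**Step 3**
Reactants: 6 (3aR,7aS)-4,4,7a-trimethyl-3a,4,5,6,7,7a-hexahydro-1H-inden-1-one
Product: 7 (3aR,7aS)-4,4,7a-trimethyloctahydro-1H-inden-1-one
Conditions: H2 (1 atm), 10% Pd/C, EtOAc, rt
Reagents that add atoms: none
Why: Catalytic hydrogenation saturates the unhindered C6=C7 bond without touching a stereocentre, which removes the vinyl group that would otherwise compete with C10 as the migrating group in step 8.

**Step 4**
Reactants: 8 2-bromoprop-2-en-1-ol; 9 ethynyl(trimethyl)silane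
Product: 10 2-methylidene-4-(trimethylsilyl)but-3-yn-1-ol
Conditions: Pd(PPh3)2Cl2 (2 mol %), CuI (4 mol %), Et3N, THF, rt
Reagents that add atoms: none
Why: Sonogashira coupling of a vinyl bromide with a terminal alkyne tolerates the free alcohol and joins C13 to C14 without creating a stereocentre.

**Step 5**
Reactants: 10 2-methylidene-4-(trimethylsilyl)but-3-yn-1-ol
Product: 12 tert-butyl(dimethyl){[(2R)-2-[(trimethylsilyl)ethynyl]oxiran-2-yl]methoxy}silane, via epoxy alcohol 11 (not isolated)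
Conditions: Ti(OiPr)4 (10 mol %), diethyl L-(+)-tartrate (12 mol %), t-BuOOH (1.5 equiv, decane), 4 Å MS, CH2Cl2, −20 °C; then P(OMe)3; TBSCl, Et3N, DMAP (cat.), −20 → 0 °C
Reagents that add atoms: tert-butyl hydroperoxide, CC(C)(C)OO; tert-butyldimethylsilyl chloride, CC(C)(C)[Si](C)(C)Cl
Why: Sharpless asymmetric epoxidation delivers oxygen to one face of the 1,1-disubstituted allylic alcohol (L-(+)-tartrate gives the 2S epoxy alcohol series) and so sets C13, and in situ silylation avoids isolating the opening-prone epoxy alcohol.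

**Step 6**
Reactants: 12 tert-butyl(dimethyl){[(2R)-2-[(trimethylsilyl)ethynyl]oxiran-2-yl]methoxy}silane; 13 acetylene
Product: 15 (2S)-1-[(tert-butyldimethylsilyl)oxy]-2-[(trimethylsilyl)ethynyl]pent-4-yn-2-ol, via lithium acetylide 14 (not isolated)
Conditions: 13 (excess), n-BuLi, THF, −78 °C; BF3·OEt2; then 12, −78 °C; H2O
Reagents that add atoms: none
Why: BF3-assisted SN2 opening of the 2,2-disubstituted epoxide by the acetylide occurs at the unsubstituted carbon C12, so the C13–O bond and its configuration stay untouched.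

**Step 7**
Reactants: 15 (2S)-1-[(tert-butyldimethylsilyl)oxy]-2-[(trimethylsilyl)ethynyl]pent-4-yn-2-ol; 7 (3aR,7aS)-4,4,7a-trimethyloctahydro-1H-inden-1-one
Product: 17 (1R,3aR,7aS)-1-[(4S)-5-[(tert-butyldimethylsilyl)oxy]-4-hydroxy-4-[(trimethylsilyl)ethynyl]pent-1-yn-1-yl]-4,4,7a-trimethyloctahydro-1H-inden-1-ol, via dilithio alkynoxide 16 (not isolated)
Conditions: 15 (1.1 equiv), n-BuLi (2.2 equiv), THF, −78 → 0 °C; then 7, −78 °C → rt; H2O
Reagents that add atoms: none
Why: The slim alkynyllithium adds 1,2 to the neopentyl ketone from the convex face (syn to the angular methyl, away from ring A and the 4α-methyl), forming the C8–C9 bond and a C8 carbinol centre that is erased again in step 8.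

**Step 8**
Reactants: 17 (1R,3aR,7aS)-1-[(4S)-5-[(tert-butyldimethylsilyl)oxy]-4-hydroxy-4-[(trimethylsilyl)ethynyl]pent-1-yn-1-yl]-4,4,7a-trimethyloctahydro-1H-inden-1-ol
Product: 20 (13S)-16-[(tert-butyldimethylsilyl)oxy]-15-(trimethylsilyl)-9α,13-epoxy-17-nor-5β-labd-14-yn-8-one, via dihydrofuranyl carbinol 18 (not isolated), via oxocarbenium ion 19 (not isolated)
Conditions: (Ph3P)AuNTf2 (5 mol %), (R)-3,3'-bis(2,4,6-triisopropylphenyl)-1,1'-binaphthyl-2,2'-diyl hydrogen phosphate (10 mol %), 4 Å MS, toluene, 0 → 40 °C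
Reagents that add atoms: none
Why: Proposed new method: monovalent gold activates the internal C9≡C11 alkyne for 5-endo-dig attack of the C13 hydroxyl (the silylated alkyne and the silyl ether stay inert) and protodeauration gives enol ether 18; the chiral phosphoric acid then protonates C11 to the C9 oxocarbenium ion 19, held as an ion pair hydrogen-bonded through the C8 hydroxyl, whose only irreversible exit is a pinacol-type 1,2-shift of the fully substituted, electron-richer C10 (not the C7 methylene) from C8 to C9 with retention at C10; this shift enlarges the cyclopentane to ring B, forges the congested C9–C10 bond and sets C9, because the small ring oxygen takes the crowded slot between C1 and the C10 methyl (hence 9α-O), a bias the phosphate is meant to reinforce; the closest known reaction types are the acid-induced pinacolic ring expansion of 1-(4,5-dihydrofuran-2-yl)cycloalkanols, the phosphoric-acid-catalysed semipinacol rearrangement of cyclobutanols to spiroethers and the gold/Brønsted acid cycloisomerisation–hydroalkoxylation of homopropargylic alcohols, which have not been merged into one operation or shown on an unstrained cyclopentanol with a migrating quaternary carbon.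

**Step 9**
Reactants: 20 (13S)-16-[(tert-butyldimethylsilyl)oxy]-15-(trimethylsilyl)-9α,13-epoxy-17-nor-5β-labd-14-yn-8-one
Product: 21 (13S)-16-[(tert-butyldimethylsilyl)oxy]-15-(trimethylsilyl)-9α,13-epoxy-17-nor-5β-labd-6-en-14-yn-8-one
Conditions: LiN(i-Pr)2 (1.2 equiv), THF, −78 °C; N-tert-butylbenzenesulfinimidoyl chloride (1.3 equiv), −78 °C
Reagents that add atoms: none
Why: C7 is the only enolisable position, and the Mukaiyama one-pot dehydrogenation of the lithium enolate at −78 °C gives the Δ6-8-ketone without the acid or heat that could move the double bond or epimerise C5.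

**Step 10**
Reactants: 21 (13S)-16-[(tert-butyldimethylsilyl)oxy]-15-(trimethylsilyl)-9α,13-epoxy-17-nor-5β-labd-6-en-14-yn-8-one
Product: 23 (13S)-8α-acetoxy-16-[(tert-butyldimethylsilyl)oxy]-15-(trimethylsilyl)-9α,13-epoxy-5β-labd-6-en-14-yne, via lithium alkoxide 22 (not isolated)
Conditions: MeLi (1.3 equiv), Et2O, −78 °C; then Ac2O (3 equiv), DMAP (cat.), −78 → 0 °C
Reagents that add atoms: methyllithium, [Li]C; acetic anhydride, CC(=O)OC(C)=O
Why: MeLi adds 1,2 to the enone from the convex β face of the cis-decalin (ring A with axial C1 shields the α face), which sets C8 as 8β-Me/8α-O, and trapping the alkoxide with Ac2O installs the tertiary acetate while no other hydroxyl is present.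

**Step 11**
Reactants: 23 (13S)-8α-acetoxy-16-[(tert-butyldimethylsilyl)oxy]-15-(trimethylsilyl)-9α,13-epoxy-5β-labd-6-en-14-yne
Product: 24 (13S)-8α-acetoxy-16-[(tert-butyldimethylsilyl)oxy]-15-(trimethylsilyl)-9α,13-epoxy-5β-labd-14-yne-6β,7β-diol
Conditions: OsO4 (5 mol %), NMO (2 equiv), acetone/H2O, rt
Reagents that add atoms: N-methylmorpholine N-oxide, C[N+]1([O-])CCOCC1; water, O
Why: Upjohn syn-dihydroxylation takes place anti to the allylic acetate and on the convex β face, which sets 7β-OH (and a transient 6β-OH), and OsO4 leaves the silylated alkyne alone.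

**Step 12**
Reactants: 24 (13S)-8α-acetoxy-16-[(tert-butyldimethylsilyl)oxy]-15-(trimethylsilyl)-9α,13-epoxy-5β-labd-14-yne-6β,7β-diol
Product: 25 (13S)-8α-acetoxy-7β-hydroxy-16-[(tert-butyldimethylsilyl)oxy]-15-(trimethylsilyl)-9α,13-epoxy-5β-labd-14-yn-6-one
Conditions: Dess–Martin periodinane (1.1 equiv), CH2Cl2, 0 °C
Reagents that add atoms: none
Why: Ligand exchange and oxidation occur at the more accessible C6 hydroxyl, because the C7 hydroxyl is neopentyl to quaternary C8, syn-axial to C11 and inductively deactivated by the neighbouring acetate (selective Dess–Martin oxidation of a vicinal diol to the ketol).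

**Step 13**
Reactants: 25 (13S)-8α-acetoxy-7β-hydroxy-16-[(tert-butyldimethylsilyl)oxy]-15-(trimethylsilyl)-9α,13-epoxy-5β-labd-14-yn-6-one
Product: 26 (13S)-8α-acetoxy-7β,16-dihydroxy-9α,13-epoxy-5β-labd-14-yn-6-one
Conditions: Bu4NF (2.5 equiv), AcOH (2.5 equiv), THF, 0 °C → rt
Reagents that add atoms: none
Why: Fluoride cleaves the C(sp)–Si and O–Si bonds in one operation, and the acetic acid buffer suppresses β-elimination of the acetate, acyl shift and C5 epimerisation (global desilylation).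

**Step 14**
Reactants: 26 (13S)-8α-acetoxy-7β,16-dihydroxy-9α,13-epoxy-5β-labd-14-yn-6-one
Product: 27 8α-acetoxy-7β-hydroxy-9α,13;15,16-diepoxy-5β-labd-14-en-6-one, the target (5R,7R,8R,9S,10S,13S)
Conditions: Mo(CO)6 (30 mol %), Me3NO (30 mol %), Et3N/Et2O, rt
Reagents that add atoms: none
Why: The amine-ligated zerovalent molybdenum carbonyl turns the terminal alkyne into a vinylidene, whose C15 is attacked by the C16 hydroxyl (endo alkynol cycloisomerisation to a 2,3-dihydrofuran), so no stereocentre is touched and the mildly basic medium preserves the acid-labile spiro enol ether.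

**Compound list**
1 | (4R)-4-[(tert-butyldimethylsilyl)oxy]cyclopent-2-en-1-one | O=C1C=C[C@H](O[Si](C)(C)C(C)(C)C)C1 | starting material
2 | 5-bromo-2-methylpent-2-ene | CC(C)=CCCBr | starting material
3 | (3S,4R)-3-(5-bromo-2-methylpentan-2-yl)-4-[(tert-butyldimethylsilyl)oxy]cyclopentan-1-one | O=C1C[C@@H](C(C)(C)CCCBr)[C@H](O[Si](C)(C)C(C)(C)C)C1 | intermediate
4 | (4R)-4-(5-bromo-2-methylpentan-2-yl)cyclopent-2-en-1-one | O=C1C[C@@H](C(C)(C)CCCBr)C=C1 | intermediate
5 | (3aS,7aS)-4,4-dimethyl-3a,4,5,6,7,7a-hexahydro-1H-inden-1-one (cis-fused) | O=C1C=C[C@@H]2C(C)(C)CCC[C@H]12 | intermediate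
6 | (3aR,7aS)-4,4,7a-trimethyl-3a,4,5,6,7,7a-hexahydro-1H-inden-1-one (7a-Me cis to 3a-H) | O=C1C=C[C@@H]2C(C)(C)CCC[C@]12C | intermediate
7 | (3aR,7aS)-4,4,7a-trimethyloctahydro-1H-inden-1-one (cis-fused) | O=C1CC[C@@H]2C(C)(C)CCC[C@]12C | intermediate
8 | 2-bromoprop-2-en-1-ol | OCC(Br)=C | starting material
9 | ethynyl(trimethyl)silane | C#C[Si](C)(C)C | starting material
10 | 2-methylidene-4-(trimethylsilyl)but-3-yn-1-ol | OCC(=C)C#C[Si](C)(C)C | intermediate
11 | [(2S)-2-[(trimethylsilyl)ethynyl]oxiran-2-yl]methanol | C1O[C@@]1(C#C[Si](C)(C)C)CO | intermediate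
12 | tert-butyl(dimethyl){[(2R)-2-[(trimethylsilyl)ethynyl]oxiran-2-yl]methoxy}silane | C1O[C@@]1(C#C[Si](C)(C)C)CO[Si](C)(C)C(C)(C)C | intermediate
13 | acetylene | C#C | starting material
14 | lithium acetylide | [Li]C#C | intermediate
15 | (2S)-1-[(tert-butyldimethylsilyl)oxy]-2-[(trimethylsilyl)ethynyl]pent-4-yn-2-ol | C#CC[C@](O)(C#C[Si](C)(C)C)CO[Si](C)(C)C(C)(C)C | intermediate
16 | O,C-dilithio derivative of 15 | [Li]C#CC[C@](O[Li])(C#C[Si](C)(C)C)CO[Si](C)(C)C(C)(C)C | intermediate
17 | propargylic diol, (1R,3aR,7aS) core, 8β-alkynyl/8α-OH, 13S | O[C@]1(C#CC[C@](O)(C#C[Si](C)(C)C)CO[Si](C)(C)C(C)(C)C)CC[C@@H]2C(C)(C)CCC[C@]12C | intermediate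
18 | (1R,3aR,7aS)-1-[(5S)-5-(silyloxymethyl)-5-(silylethynyl)-4,5-dihydrofuran-2-yl]-4,4,7a-trimethyloctahydro-1H-inden-1-ol | O[C@]1(C2=CC[C@](O2)(C#C[Si](C)(C)C)CO[Si](C)(C)C(C)(C)C)CC[C@@H]3C(C)(C)CCC[C@]13C | intermediate
19 | C9 oxocarbenium ion derived from 18 (phosphate ion pair) | O[C@]1(C2=[O+][C@@](C#C[Si](C)(C)C)(CO[Si](C)(C)C(C)(C)C)CC2)CC[C@@H]3C(C)(C)CCC[C@]13C | intermediate
20 | (13S)-16-TBSO-15-TMS-9α,13-epoxy-17-nor-5β-labd-14-yn-8-one | O=C1CC[C@@H]2C(C)(C)CCC[C@]2(C)[C@@]12CC[C@](C#C[Si](C)(C)C)(CO[Si](C)(C)C(C)(C)C)O2 | intermediate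
21 | (13S)-16-TBSO-15-TMS-9α,13-epoxy-17-nor-5β-labd-6-en-14-yn-8-one | O=C1C=C[C@@H]2C(C)(C)CCC[C@]2(C)[C@@]12CC[C@](C#C[Si](C)(C)C)(CO[Si](C)(C)C(C)(C)C)O2 | intermediate
22 | lithium 8α-alkoxide (8β-methyl) of the Δ6 alcohol | [Li]O[C@]1(C)C=C[C@@H]2C(C)(C)CCC[C@]2(C)[C@@]12CC[C@](C#C[Si](C)(C)C)(CO[Si](C)(C)C(C)(C)C)O2 | intermediate
23 | (13S)-8α-acetoxy-16-TBSO-15-TMS-9α,13-epoxy-5β-labd-6-en-14-yne | CC(=O)O[C@]1(C)C=C[C@@H]2C(C)(C)CCC[C@]2(C)[C@@]12CC[C@](C#C[Si](C)(C)C)(CO[Si](C)(C)C(C)(C)C)O2 | intermediate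
24 | (13S)-8α-acetoxy-16-TBSO-15-TMS-9α,13-epoxy-5β-labd-14-yne-6β,7β-diol | CC(=O)O[C@]1(C)[C@@H](O)[C@@H](O)[C@@H]2C(C)(C)CCC[C@]2(C)[C@@]12CC[C@](C#C[Si](C)(C)C)(CO[Si](C)(C)C(C)(C)C)O2 | intermediate
25 | (13S)-8α-acetoxy-7β-hydroxy-16-TBSO-15-TMS-9α,13-epoxy-5β-labd-14-yn-6-one | CC(=O)O[C@]1(C)[C@@H](O)C(=O)[C@@H]2C(C)(C)CCC[C@]2(C)[C@@]12CC[C@](C#C[Si](C)(C)C)(CO[Si](C)(C)C(C)(C)C)O2 | intermediate
26 | (13S)-8α-acetoxy-7β,16-dihydroxy-9α,13-epoxy-5β-labd-14-yn-6-one | CC(=O)O[C@]1(C)[C@@H](O)C(=O)[C@@H]2C(C)(C)CCC[C@]2(C)[C@@]12CC[C@](C#C)(CO)O2 | intermediate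
27 | 8α-acetoxy-7β-hydroxy-9α,13;15,16-diepoxy-5β-labd-14-en-6-one (CNP0275274.1) | CC(=O)O[C@]1(C)[C@@H](O)C(=O)[C@@H]2C(C)(C)CCC[C@]2(C)[C@@]12CC[C@@]1(C=COC1)O2 | target

**Step count.** Total: 14 steps. Longest linear sequence: 11 steps (steps 1–3, then 7–14). The branch of steps 4–6, then 7–14, is equally long.

**Three steps most likely to fail**

**Step 8 (the new cascade).** It may stall at 18, dehydrate the carbinol, or give the C9 epimer; the antipodal phosphoric acid is the first control.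
- The fallback uses known chemistry, sets out from 15 (with 7) and comes back at 20.
- Mo(CO)6/Me3NO/Et3N cycloisomerisation of the terminal alkynol gives the 2,2-disubstituted 2,3-dihydrofuran F1.
- t-BuLi lithiates its vinylic O–CH position, and the vinyllithium adds to 7 to give carbinol 18, now as an isolated compound.
- NBS in CH2Cl2 with propylene oxide triggers the irreversible bromonium-induced pinacol-type ring expansion to the 11-bromo spiro ketone F2.
- Bu3SnH/AIBN removes the bromine to give 20.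

**Step 10.** MeLi may attack the α face and give the 8-epimer, or the hindered alkoxide may resist acetylation.
- The fallback sets out from 21 and comes back at 25, so steps 11 and 12 are not needed.
- MeLi followed by water gives the tertiary allylic alcohol F3; either C8 epimer serves.
- Pyridinium chlorochromate effects the oxidative 1,3-transposition to the 8-methyl-Δ7-6-ketone F4.
- H2O2/NaOH epoxidises it on the convex β face to the 7β,8β-epoxy ketone F5.
- Acetolysis (AcOH, catalytic BF3·OEt2, 0 °C) opens the epoxide at tertiary C8 with inversion, so 8α-OAc and the free 7β-OH arise together.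

**Step 12.** The oxidation may take the C7 hydroxyl or run on to the diketone.
- The fallback sets out from 23 and comes back at 25, avoiding the diol altogether.
- mCPBA epoxidises Δ6 anti to the acetate to give the 6β,7β-epoxide F6.
- DMSO with catalytic BF3·OEt2 attacks the less hindered C6 in a trans-diaxial opening.
- i-Pr2NEt collapses the alkoxysulfonium salt to the C6 ketone, and the epoxide oxygen remains as 7β-OH.

**Further compounds**
F1 | step 8 | (2S)-2-{[(tert-butyldimethylsilyl)oxy]methyl}-2-[(trimethylsilyl)ethynyl]-2,3-dihydrofuran | C1=CC[C@](O1)(C#C[Si](C)(C)C)CO[Si](C)(C)C(C)(C)C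
F2 | step 8 | 11-bromo derivative of 20 (C11 epimers) | O=C1CC[C@@H]2C(C)(C)CCC[C@]2(C)[C@@]12C(Br)C[C@](C#C[Si](C)(C)C)(CO[Si](C)(C)C(C)(C)C)O2
F3 | step 10 | 8-hydroxy-8-methyl-Δ6 tertiary allylic alcohol (C8 epimers) | OC1(C)C=C[C@@H]2C(C)(C)CCC[C@]2(C)[C@@]12CC[C@](C#C[Si](C)(C)C)(CO[Si](C)(C)C(C)(C)C)O2
F4 | step 10 | (13S)-16-TBSO-15-TMS-9α,13-epoxy-5β-labd-7-en-14-yn-6-one | CC1=CC(=O)[C@@H]2C(C)(C)CCC[C@]2(C)[C@@]12CC[C@](C#C[Si](C)(C)C)(CO[Si](C)(C)C(C)(C)C)O2
F5 | step 10 | 7β,8β-epoxide of F4 | C[C@]12O[C@H]1C(=O)[C@@H]3C(C)(C)CCC[C@]3(C)[C@@]24CC[C@](C#C[Si](C)(C)C)(CO[Si](C)(C)C(C)(C)C)O4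
F6 | step 12 | 6β,7β-epoxide of 23 | CC(=O)O[C@]1(C)[C@H]2O[C@H]2[C@@H]3C(C)(C)CCC[C@]3(C)[C@@]14CC[C@](C#C[Si](C)(C)C)(CO[Si](C)(C)C(C)(C)C)O4
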